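## The problem

Eudesmane numbering is used throughout: C1–C15 for the methylenedecalin half, primed numbers for the lactone half, and the same numbers for the open-chain precursors.

Target 22 is an unsymmetrical dimer of two C15 units. The only link between them is a 3,4-dihydro-2H-pyran ring, O–C12H=C11–C13H2–C13'H2–C11', whose C11' is also the α-carbon of the γ-lactone. C11' is therefore a spiro, oxygen-bearing, fully substituted stereocentre.

There are eight stereocentres: C5, C7 and C10 in the decalin half, C4', C7', C8' and C10' in the lactone half, and C11'. The two sets are separated by the flat enol ether and cannot control each other, so each half must be enantiopure on its own and of the matching absolute sense. C11' sits on the cis-fused bicyclic lactone and can be controlled by its convex face.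

The lactone half, stereocentres included, is (+)-alantolactone (21). The decalin half is not a natural-type eudesmane: C10 is (S) where C10' is (R), and the ring fusion is cis. It has to be built de novo and asymmetrically.

The groups that limit the choice of reagents are:
- the enol ether (acid);
- the 4(15)-exocyclic alkene (acid, hydrogenation, isomerisation);
- the α-methylene lactone of 21 (nucleophiles, amines);
- C5, which can epimerise to the trans-fused series as long as C4 is a carbonyl.

Two features make a short route possible. First, C5, C7 and C10 all lie on ring B with H5, the C10 methyl and the C7 side chain on one face. This is the pattern produced when a vinyl ketone C6=C5–C4(=O) is tied through C3–C2–C1 to the inside position of C10 in a C10=C9–C8=C7 diene. Second, the dihydropyran is the retron of an oxa-Diels–Alder reaction between an α-methylene aldehyde (O=C12–C11=C13) and the exocyclic alkene C11'=C13' of an α-methylene lactone.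

## Retrosynthesis

**Dihydropyran ring (22 ⇒ 20 + 21).** The O–C11' and C13–C13' bonds are cut in a retro-oxa-Diels–Alder sense. This gives the 2-substituted acrolein 20 and the α-methylene lactone 21. The neighbouring cuts (C11–C13 by alkylation, or O–C12 by lactol chemistry) would need a pre-hydroxylated C11', a homologated C13' and several redox steps. The cycloaddition cut halves the molecule, removes the spiro centre and leaves the acid-labile enol ether to the last step. 21 is bought, so four stereocentres cost no steps. The forward reaction must join oxygen to C11' and C13 to C13' (the head-to-head sense of acrolein dimerisation) and must approach the lactone from its convex face.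

**Enal (20 ⇒ 19 ⇒ 18 ⇒ 17).** The C11=C13 bond is cut back to aldehyde 19 (α-methylenation with formaldehyde). 19 comes from alcohol 18 and silyl ether 17. α-Methylene aldehydes dimerise on standing, so 20 is made last from a stable precursor. C12 travels as a tert-butyldiphenylsilyl ether, which is robust to acid and Lewis acid and too bulky to compete for a Lewis acid.

**Exocyclic methylene and ring saturation (17 ⇒ 16 ⇒ 15).** C4=C15 is traced to the C4 ketone of 16, and the saturated C8–C9 bond to the alkene of 15. The ketone thus serves twice: as the activating group of the dienophile and as the source of the methylene. The forward steps must hydrogenate before the methylene is present and must methylenate without enolising toward C5.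

**Rings A and B (15 ⇒ 14).** The C5–C10 and C6–C7 bonds are cut in a retro-Diels–Alder sense. Octalone 15, with two rings and three stereocentres, becomes the achiral open-chain trienone 14. An annulation of a cyclohexanone would favour the trans-fused, natural-type relative configuration and would leave C7 to be set separately. An intermolecular cycloaddition would struggle to form the quaternary C10 with regiocontrol. In the intramolecular mode the (Z) geometry at C10 and the (E) geometry at C7 fix all relative configuration. Only the enantioface of the vinyl ketone is left to an external controller.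

**Vinyl ketone (14 ⇒ 13 ⇒ 12 ⇒ 11).** The C4–C5 bond is cut: 14 comes from allylic alcohol 13 by oxidation, and 13 from aldehyde 12 and a vinyl Grignard reagent. 12 is stored as dioxolane 11. The vinyl ketone is unmasked last because it polymerises and cyclises on its own.

**Diene (11 ⇒ 4 + 5 + 6).** The C8–C9 bond (sp2–sp2 coupling) and the C1–C10 bond (carbometallation) are cut. Syn-carbocupration of propyne (6) with the copper reagent from chloride 5 puts the tether and the metal cis on the new alkene. This is the inside placement the key step needs. Carboalumination of a tether-bearing alkyne would give the opposite isomer, and Wittig chemistry gives mixtures at trisubstituted alkenes. Coupling with (E)-iodoalkene 4 with retention completes the (Z,E)-diene. Carbon sources: 5 gives C1–C4; 6 gives C9, C10 and C14; 4 gives C7, C8, C11 and C12.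

**Iodoalkene (4 ⇒ 2 ⇒ 1).** The C8–I bond and the silyl ether are cut. Hydrozirconation–iodination of silyl ether 2, made from but-3-yn-1-ol (1), gives only the (E)-iodide.

## Roads not taken

**Alternative 1:** The cut is the C8'–O bond of the γ-lactone. The precursor is dienoic acid A2, to be assembled from a chiral-pool isopropenylcyclohexenone by annulation and oxidation of the isopropenyl group. In the forward key step Pd(OAc)2, a bidentate ligand and an oxidant would palladate the C8' methylene through a six-membered carboxylate-bound palladacycle. C–O bond formation would then close the cis-fused lactone A1.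
- Merits: no oxygen need be carried at C8'; the cis fusion follows from the palladacycle; the lactone half becomes fully synthetic in either enantiomeric series.
- Weak points: A2 is an acrylic acid with an sp2 α-carbon and a tertiary, doubly allylic C7'–H. Allylic palladation and π-allyl pathways at C7' or C6' compete with the unactivated C8' methylene. Carboxyl-directed γ-lactonisations are established for saturated acids, not for this class. The oxidant also meets two alkenes.
- Comparison: A1 is identical with 21, so this road spends roughly ten steps and one unprecedented step on a compound that can be bought. It is better in independence from natural supply and in access to modified lactone halves. The chosen plan sets step economy against that, and places its one unproven step on the half that cannot be bought. This road also leaves the decalin half and the union unsolved.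

**Alternative 2:** The cut is the C9'–C10' bond of ring B of the lactone half. The (Z)-triene A4 (C10'=C5'–C6'=C7'–C8'(OSi)=C9') would undergo a thermal disrotatory 6π-electrocyclisation to the 5,7-diene silyl enol ether A3.
- Merits: the step needs no reagent; it forms ring B and the quaternary C10' at once; it delivers oxygen at C8' and a dienol ether for later functionalisation at C7'.
- Weak points: the central C6'=C7' alkene must be (Z), the less stable geometry. The closing terminus C10' is fully substituted, so hydrogen shifts compete at the temperatures needed. The sense of disrotation, which sets C10' relative to C4', is steered only by a methyl group two atoms away. After A3 the acrylate carbons, the C8' reduction and the lactone closure are still to come, with regiochemistry (C7' against C5') and facial questions of their own.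
- Comparison: this would be the shortest de novo entry to the bicyclic core of the lactone half. Like Alternative 1, it makes what the chosen plan buys and adds nothing for the decalin half. The chosen plan forgoes synthetic access to the lactone half and gains about ten steps and freedom from two doubtful selectivities.

**Alternative 3:** The cuts are C11–C13 and O–C12. The lithium enolate of ester A6 would be alkylated by primary iodide A7. On desilylation the C11' alkoxide would close onto the ester to give spiro bis-lactone A5. The δ-lactone would then be reduced to the lactol and dehydrated to the enol ether.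
- Merits: all steps are ionic and run at low temperature. C11' is set on the lactone fragment before the halves meet and can be verified. There is no question of cycloaddition regiochemistry or enal dimerisation.
- Weak points: A7 needs about five steps from 21 (one-carbon homologation at C13', hydroxylation at C11', protection, iodide), and A6 needs two from 19. The δ-lactone of A5 must be half-reduced in the presence of the γ-lactone. A C11 stereocentre is made only to be destroyed.
- Comparison: this road is better in predictability at C11' and in avoiding a forcing thermal step. The chosen plan forms the same ring in one protecting-group-free, atom-economic step and relies on the convex face of 21 for C11'. If that reliance fails, this alternative is the natural replacement for the end game.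

Key step: step 7

Remark 1: (+)-alantolactone (21), a commercial single-enantiomer natural product whose four stereocentres are those of the lactone half, is used as purchased.

Remark 2: the oxazaborolidinium made from (S)-α,α-diphenylprolinol is assumed to expose the enantioface of the s-cis vinyl ketone that leads to 15; the mirror-image catalyst is equally available if the sense proves opposite.

## Route

Step 1
Reactants: 1 but-3-yn-1-ol
Product: 2 (but-3-yn-1-yloxy)(tert-butyl)diphenylsilane
Conditions: TBDPSCl, imidazole, CH2Cl2, 0 °C → rt
Reagents that add atoms: tert-butyl(chloro)diphenylsilane, CC(C)(C)[Si](Cl)(c1ccccc1)c1ccccc1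
Why: Imidazole-assisted silylation of a primary alcohol; the tert-butyldiphenylsilyl group is chosen because it must survive the acetal hydrolysis of step 4 and the strong Lewis acid of step 7.

Step 2
Reactants: 2 (but-3-yn-1-yloxy)(tert-butyl)diphenylsilane
Product: 4 (E)-tert-butyl[(4-iodobut-3-en-1-yl)oxy]diphenylsilane, via alkenylzirconocene chloride 3 (not isolated)
Conditions: Cp2Zr(H)Cl, THF, rt; then I2, 0 °C
Reagents that add atoms: iodine, II
Why: Hydrozirconation adds Zr–H syn with zirconium at the terminal carbon, and iodinolysis of the C–Zr bond goes with retention, so only the (E)-iodoalkene is expected.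

Step 3
Reactants: 5 2-(3-chloropropyl)-1,3-dioxolane, 6 propyne, 4 (E)-tert-butyl[(4-iodobut-3-en-1-yl)oxy]diphenylsilane
Product: 11 2-[(4Z,6E)-9-(tert-butyldiphenylsilyloxy)-4-methylnona-4,6-dien-1-yl]-1,3-dioxolane, via Grignard reagent 7 (not isolated), via alkylcopper 8 (not isolated), via alkenylcopper 9 (not isolated), via alkenylzinc bromide 10 (not isolated)
Conditions: 5, Mg, THF (minimum), 50 °C; CuBr·SMe2, Et2O/Me2S, −45 °C; 6 (excess), −25 °C; then ZnBr2, Pd(PPh3)4 (5 mol %), 4, THF, −20 °C → rt
Reagents that add atoms: none
Why: Normant carbocupration: the alkylcopper adds syn across propyne with the alkyl group on the methyl-bearing carbon, so the metal ends cis to the tether. Transmetallation to zinc and Negishi-type coupling on zerovalent palladium keep the geometry of both alkenyl partners, which defines the (4Z,6E)-diene.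

Step 4
Reactants: 11 2-[(4Z,6E)-9-(tert-butyldiphenylsilyloxy)-4-methylnona-4,6-dien-1-yl]-1,3-dioxolane
Product: 12 (5Z,7E)-10-(tert-butyldiphenylsilyloxy)-5-methyldeca-5,7-dienal
Conditions: PPTS (cat.), acetone/H2O, reflux
Reagents that add atoms: water, O
Why: Mild acid-catalysed acetal hydrolysis; pyridinium tosylate is too weak an acid to protonate the diene or to cleave the tert-butyldiphenylsilyl ether.

Step 5
Reactants: 12 (5Z,7E)-10-(tert-butyldiphenylsilyloxy)-5-methyldeca-5,7-dienal
Product: 13 (7Z,9E)-12-(tert-butyldiphenylsilyloxy)-7-methyldodeca-1,7,9-trien-3-ol (racemic at C3 of the chain)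
Conditions: CH2=CHMgBr, THF, −78 → 0 °C
Reagents that add atoms: vinylmagnesium bromide, C=C[Mg]Br
Why: Grignard 1,2-addition to an unhindered aldehyde; the carbinol centre is formed as a racemate and is removed in step 6.

Step 6
Reactants: 13 (7Z,9E)-12-(tert-butyldiphenylsilyloxy)-7-methyldodeca-1,7,9-trien-3-ol
Product: 14 (7Z,9E)-12-(tert-butyldiphenylsilyloxy)-7-methyldodeca-1,7,9-trien-3-one
Conditions: Dess–Martin periodinane, NaHCO3, CH2Cl2, 0 °C; cold filtration, used at once
Reagents that add atoms: none
Why: Dess–Martin oxidation of a secondary allylic alcohol under buffered, non-nucleophilic conditions should give the vinyl ketone without conjugate addition; the product is kept cold in solution because it polymerises and slowly cyclises.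

Step 7
Reactants: 14 (7Z,9E)-12-(tert-butyldiphenylsilyloxy)-7-methyldodeca-1,7,9-trien-3-one
Product: 15 (4aS,7S,8aR)-7-[2-(tert-butyldiphenylsilyloxy)ethyl]-4a-methyl-3,4,4a,7,8,8a-hexahydronaphthalen-1(2H)-one (eudesmane numbering 5R,7S,10S; H5, the C10 methyl and the C7 side chain on one face)
Conditions: (S)-3,3-diphenyl-1-(o-tolyl)tetrahydro-1H,3H-pyrrolo[1,2-c][1,3,2]oxazaborole·HNTf2 (N-protonated oxazaborolidinium triflimide, 20 mol %), CH2Cl2, −78 → −20 °C; Et3N quench
Reagents that add atoms: none
Why: Proposed new method: the boron of the oxazaborolidinium binds the C4 carbonyl and lowers the LUMO of the C5=C6 vinyl group, and the (Z,E)-diene adds in a concerted, asynchronous type 1 intramolecular Diels–Alder reaction in which the C6–C7 bond (enone β-carbon to the CH terminus of the diene) runs ahead of C5–C10; the closest known reaction types are the thermal and Lewis-acid-promoted cyclisation of 1,7,9-decatrien-3-ones to cis-octalones and the oxazaborolidinium-catalysed enantioselective Diels–Alder reaction of vinyl ketones, which have not been combined on a (Z)-diene with a fully substituted terminus. Ring B is closed by the cycloaddition itself, since both new bonds lie in it, and ring A is closed by the C5–C10 bond because the C1–C3 tether already joins C4 to C10. The tether occupies the inside position at C10 and holds the enone s-cis, so only the transition state leading to the cis ring fusion is attainable, which places H5 cis to the outside methyl at C10. The (E) geometry at C7 puts the silyloxyethyl group outside, and suprafacial addition across the diene sets it cis to the C10 methyl. The absolute configuration comes from the enantioface of the vinyl ketone left open by the catalyst. The step needs enantioface selectivity and a catalysed rate well above the racemic background. The slow uncatalysed closure of a (Z)-diene at low temperature and the bulky, weakly basic silyl ether, which does not compete for boron, are what secure this.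

Step 8
Reactants: 15 (4aS,7S,8aR)-7-[2-(tert-butyldiphenylsilyloxy)ethyl]-4a-methyl-3,4,4a,7,8,8a-hexahydronaphthalen-1(2H)-one
Product: 16 (4aS,7S,8aR)-7-[2-(tert-butyldiphenylsilyloxy)ethyl]-4a-methyloctahydronaphthalen-1(2H)-one
Conditions: H2 (1 atm), 5% Pt/C, EtOAc, rt
Reagents that add atoms: none
Why: Heterogeneous hydrogenation of a cis-disubstituted ring alkene; platinum is preferred to palladium to limit double-bond migration toward C7, and no stereocentre is created.

Step 9
Reactants: 16 (4aS,7S,8aR)-7-[2-(tert-butyldiphenylsilyloxy)ethyl]-4a-methyloctahydronaphthalen-1(2H)-one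
Product: 17 tert-butyl{2-[(2S,4aS,8aS)-4a-methyl-8-methylidenedecahydronaphthalen-2-yl]ethoxy}diphenylsilane
Conditions: Zn, CH2Br2, TiCl4, THF/CH2Cl2, 0 °C → rt
Reagents that add atoms: dibromomethane, BrCBr
Why: Takai–Lombardo methylenation; the weakly basic zinc–titanium methylene reagent converts hindered, enolisable ketones without epimerising the α-stereocentre, so the cis fusion at C5 should be kept.

Step 10
Reactants: 17 tert-butyl{2-[(2S,4aS,8aS)-4a-methyl-8-methylidenedecahydronaphthalen-2-yl]ethoxy}diphenylsilane
Product: 18 2-[(2S,4aS,8aS)-4a-methyl-8-methylidenedecahydronaphthalen-2-yl]ethan-1-ol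
Conditions: Bu4NF, THF, rt
Reagents that add atoms: none
Why: Fluoride cleavage of the silyl ether; nothing else in the molecule reacts with fluoride.

Step 11
Reactants: 18 2-[(2S,4aS,8aS)-4a-methyl-8-methylidenedecahydronaphthalen-2-yl]ethan-1-ol
Product: 19 2-[(2S,4aS,8aS)-4a-methyl-8-methylidenedecahydronaphthalen-2-yl]acetaldehyde
Conditions: Dess–Martin periodinane, NaHCO3, CH2Cl2, 0 °C → rt
Reagents that add atoms: none
Why: Dess–Martin oxidation of a primary alcohol stops at the aldehyde and leaves the exocyclic alkene alone; C7 is β to the carbonyl and cannot epimerise.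

Step 12
Reactants: 19 2-[(2S,4aS,8aS)-4a-methyl-8-methylidenedecahydronaphthalen-2-yl]acetaldehyde
Product: 20 2-[(2S,4aS,8aS)-4a-methyl-8-methylidenedecahydronaphthalen-2-yl]prop-2-enal
Conditions: 37% aq. HCHO, pyrrolidine (10 mol %), EtCO2H (10 mol %), i-PrOH, 45 °C
Reagents that add atoms: formaldehyde, C=O
Why: Amine-catalysed Mannich condensation with formaldehyde followed by elimination (organocatalytic α-methylenation of an aldehyde) gives the 2-substituted acrolein; the product dimerises on standing and is used directly.

Step 13
Reactants: 20 2-[(2S,4aS,8aS)-4a-methyl-8-methylidenedecahydronaphthalen-2-yl]prop-2-enal, 21 (+)-alantolactone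
Product: 22 the target: spiro adduct in which the 3,4-dihydro-2H-pyran O–C12H=C11–C13H2–C13'H2–C11' joins C7 of the (5S,7S,10S)-4(15)-methylenedecalin to the lactone α-carbon C11' (R) of the alantolactone-derived half (4'S,7'S,8'R,10'R; 5'(6')-ene), the pyran oxygen on the face of H7'
Conditions: 21 (3 equiv), BHT (cat.), toluene, sealed tube, 120 °C
Reagents that add atoms: none
Why: Thermal oxa-Diels–Alder reaction of a 2-substituted acrolein (1-oxadiene O=C12–C11=C13) with an α-alkylacrylate-type dienophile (C11'=C13'), with the head-to-head regiochemistry of acrolein dimerisation (oxygen to C11', C13 to C13'). The heterodiene should add to the convex face of the cis-fused lactone, the face of H7' and opposite C6', which sets the spiro centre C11' as (R). No other stereocentre is formed, and the excess of 21 disfavours self-dimerisation of 20.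

## Compound list

1 | but-3-yn-1-ol | C#CCCO | starting material
2 | (but-3-yn-1-yloxy)(tert-butyl)diphenylsilane | C#CCCO[Si](c1ccccc1)(c1ccccc1)C(C)(C)C | intermediate
3 | (E)-[4-(tert-butyldiphenylsilyloxy)but-1-en-1-yl]bis(cyclopentadienyl)zirconium chloride (cyclopentadienyl rings drawn σ-bonded) | Cl[Zr](/C=C/CCO[Si](c1ccccc1)(c1ccccc1)C(C)(C)C)(C1C=CC=C1)C1C=CC=C1 | intermediate (not isolated)
4 | (E)-tert-butyl[(4-iodobut-3-en-1-yl)oxy]diphenylsilane | I/C=C/CCO[Si](c1ccccc1)(c1ccccc1)C(C)(C)C | intermediate
5 | 2-(3-chloropropyl)-1,3-dioxolane | ClCCCC1OCCO1 | starting material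
6 | propyne | CC#C | starting material
7 | [3-(1,3-dioxolan-2-yl)propyl]magnesium chloride | Cl[Mg]CCCC1OCCO1 | intermediate (not isolated)
8 | [3-(1,3-dioxolan-2-yl)propyl]copper (as its magnesium halide–dimethyl sulfide complex) | [Cu]CCCC1OCCO1 | intermediate (not isolated)
9 | (Z)-[5-(1,3-dioxolan-2-yl)-2-methylpent-1-en-1-yl]copper (copper cis to the chain) | [Cu]/C=C(/C)CCCC1OCCO1 | intermediate (not isolated)
10 | (Z)-[5-(1,3-dioxolan-2-yl)-2-methylpent-1-en-1-yl]zinc bromide | Br[Zn]/C=C(/C)CCCC1OCCO1 | intermediate (not isolated)
11 | 2-[(4Z,6E)-9-(tert-butyldiphenylsilyloxy)-4-methylnona-4,6-dien-1-yl]-1,3-dioxolane | CC(C)(C)[Si](c1ccccc1)(c1ccccc1)OCC/C=C/C=C(/C)CCCC1OCCO1 | intermediate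
12 | (5Z,7E)-10-(tert-butyldiphenylsilyloxy)-5-methyldeca-5,7-dienal | O=CCCC/C(C)=C\C=C\CCO[Si](c1ccccc1)(c1ccccc1)C(C)(C)C | intermediate
13 | (7Z,9E)-12-(tert-butyldiphenylsilyloxy)-7-methyldodeca-1,7,9-trien-3-ol (racemic at C3) | C=CC(O)CCC/C(C)=C\C=C\CCO[Si](c1ccccc1)(c1ccccc1)C(C)(C)C | intermediate
14 | (7Z,9E)-12-(tert-butyldiphenylsilyloxy)-7-methyldodeca-1,7,9-trien-3-one | C=CC(=O)CCC/C(C)=C\C=C\CCO[Si](c1ccccc1)(c1ccccc1)C(C)(C)C | intermediate
15 | (4aS,7S,8aR)-7-[2-(tert-butyldiphenylsilyloxy)ethyl]-4a-methyl-3,4,4a,7,8,8a-hexahydronaphthalen-1(2H)-one | O=C1CCC[C@@]2(C)C=C[C@H](CCO[Si](c3ccccc3)(c3ccccc3)C(C)(C)C)C[C@@H]12 | intermediate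
16 | (4aS,7S,8aR)-7-[2-(tert-butyldiphenylsilyloxy)ethyl]-4a-methyloctahydronaphthalen-1(2H)-one | O=C1CCC[C@@]2(C)CC[C@H](CCO[Si](c3ccccc3)(c3ccccc3)C(C)(C)C)C[C@@H]12 | intermediate
17 | tert-butyl{2-[(2S,4aS,8aS)-4a-methyl-8-methylidenedecahydronaphthalen-2-yl]ethoxy}diphenylsilane | C=C1CCC[C@@]2(C)CC[C@H](CCO[Si](c3ccccc3)(c3ccccc3)C(C)(C)C)C[C@@H]12 | intermediate
18 | 2-[(2S,4aS,8aS)-4a-methyl-8-methylidenedecahydronaphthalen-2-yl]ethan-1-ol | C=C1CCC[C@@]2(C)CC[C@H](CCO)C[C@@H]12 | intermediate
19 | 2-[(2S,4aS,8aS)-4a-methyl-8-methylidenedecahydronaphthalen-2-yl]acetaldehyde | C=C1CCC[C@@]2(C)CC[C@H](CC=O)C[C@@H]12 | intermediate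
20 | 2-[(2S,4aS,8aS)-4a-methyl-8-methylidenedecahydronaphthalen-2-yl]prop-2-enal | C=C1CCC[C@@]2(C)CC[C@H](C(=C)C=O)C[C@@H]12 | intermediate
21 | (+)-alantolactone, (3aR,5S,8aR,9aR)-5,8a-dimethyl-3-methylidene-3a,5,6,7,8,8a,9,9a-octahydronaphtho[2,3-b]furan-2(3H)-one | C=C1C(=O)O[C@@H]2C[C@@]3(C)CCC[C@H](C)C3=C[C@@H]21 | starting material
22 | target spiro adduct (decalin half 5S,7S,10S; lactone half 4'S,7'S,8'R,10'R; spiro C11' R) | C=C1CCC[C@@]2(C)CC[C@H](C3=CO[C@@]4(CC3)C(=O)O[C@@H]3C[C@@]5(C)CCC[C@H](C)C5=C[C@@H]34)C[C@@H]12 | target

## Step count and risks

Total step count: 13.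

Longest linear sequence: 13 steps (1 → 22, steps 1–13). Compounds 5 and 6 enter at step 3 and 21 enters at step 13. C5, C7 and C10 are set in step 7, C11' in step 13, and C4', C7', C8' and C10' arrive with 21.

**Step 7 (key step, proposed new method).**
- What may go wrong: poor enantioface discrimination, because the tether forces the vinyl ketone into an s-cis geometry for which the sense and level of induction by the oxazaborolidinium are not established. Acid-induced isomerisation of the trisubstituted (Z)-alkene before cyclisation is a second possibility.
- Fallback: starting from 14, the same cycloaddition is run without a chiral controller (Me2AlCl, CH2Cl2, −78 → −20 °C, or simple warming). This is the known mode for such trienones. It should give 15 together with its (4aR,7R,8aS) enantiomer F1. The two are separated by preparative chromatography on a chiral stationary phase, and the route is rejoined at 15.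

**Step 13.**
- What may go wrong: slow cross-cycloaddition between two electron-poor partners, so that on prolonged heating self-dimerisation of the enal and ene or isomerisation reactions at the 4(15)-alkene take over. Incomplete facial selectivity at C11' is also possible.
- Fallback: the exocyclic alkene is kept out of the thermal step. Starting from 16, desilylation (Bu4NF) gives keto alcohol F2. Dess–Martin oxidation gives keto aldehyde F3. α-Methylenation with formaldehyde gives keto enal F4, which is heated with 21, under more forcing conditions if needed, to the 4-oxo adduct F5. A final Takai–Lombardo methylenation, which leaves lactones and enol ethers untouched, rejoins the route at 22.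

**Step 3.**
- What may go wrong: incomplete carbometallation of propyne by the functionalised alkylcopper when tetrahydrofuran is present, and homocoupling or loss of alkenyl geometry during the copper-to-zinc-to-palladium relay.
- Fallback: the two partners are isolated and joined by a boron-based coupling. Alkenylcopper 9, made from 5 and 6 as before, is quenched with iodine to give 2-[(4Z)-5-iodo-4-methylpent-4-en-1-yl]-1,3-dioxolane F6, which is purified. Alkyne 2 is hydroborated with pinacolborane (Cp2Zr(H)Cl cat.) to the (E)-alkenyl pinacolboronate F7. Suzuki–Miyaura coupling (Pd(PPh3)4, aq. K3PO4, THF) rejoins the route at 11.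

**Step 9.**
- What may go wrong: enolisation of the hindered C4 ketone instead of methylene transfer, with return of ketone or epimerisation at C5 toward the trans-fused series.
- Fallback: a Peterson olefination. Starting from 16, Me3SiCH2Li/CeCl3 (a non-basic organocerium addition) gives β-hydroxysilane F8 as either C4 epimer. Elimination with KH in THF rejoins the route at 17.

## Further compounds

F1 | step 7 | (4aR,7R,8aS)-7-[2-(tert-butyldiphenylsilyloxy)ethyl]-4a-methyl-3,4,4a,7,8,8a-hexahydronaphthalen-1(2H)-one (enantiomer of 15) | O=C1CCC[C@]2(C)C=C[C@@H](CCO[Si](c3ccccc3)(c3ccccc3)C(C)(C)C)C[C@H]12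
F2 | step 13 | (4aS,7S,8aR)-7-(2-hydroxyethyl)-4a-methyloctahydronaphthalen-1(2H)-one | O=C1CCC[C@@]2(C)CC[C@H](CCO)C[C@@H]12
F3 | step 13 | 2-[(2S,4aS,8aR)-4a-methyl-8-oxodecahydronaphthalen-2-yl]acetaldehyde | O=C1CCC[C@@]2(C)CC[C@H](CC=O)C[C@@H]12
F4 | step 13 | 2-[(2S,4aS,8aR)-4a-methyl-8-oxodecahydronaphthalen-2-yl]prop-2-enal | O=C1CCC[C@@]2(C)CC[C@H](C(=C)C=O)C[C@@H]12
F5 | step 13 | 4-oxo analogue of 22 (C4 ketone in place of the 4(15)-alkene) | O=C1CCC[C@@]2(C)CC[C@H](C3=CO[C@@]4(CC3)C(=O)O[C@@H]3C[C@@]5(C)CCC[C@H](C)C5=C[C@@H]34)C[C@@H]12
F6 | step 3 | 2-[(4Z)-5-iodo-4-methylpent-4-en-1-yl]-1,3-dioxolane | I/C=C(/C)CCCC1OCCO1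
F7 | step 3 | (E)-tert-butyldiphenyl{[4-(4,4,5,5-tetramethyl-1,3,2-dioxaborolan-2-yl)but-3-en-1-yl]oxy}silane | CC1(C)OB(/C=C/CCO[Si](c2ccccc2)(c2ccccc2)C(C)(C)C)OC1(C)C
F8 | step 9 | (4aS,7S,8aR)-7-[2-(tert-butyldiphenylsilyloxy)ethyl]-4a-methyl-1-[(trimethylsilyl)methyl]decahydronaphthalen-1-ol (either C1 epimer) | C[Si](C)(C)CC1(O)CCC[C@@]2(C)CC[C@H](CCO[Si](c3ccccc3)(c3ccccc3)C(C)(C)C)C[C@@H]12
A1 | alternative 1 | tricyclic α-methylene 8β,12-lactone (identical with 21) | C=C1C(=O)O[C@@H]2C[C@@]3(C)CCC[C@H](C)C3=C[C@@H]21
A2 | alternative 1 | (4S,7R,10R)-eudesma-5,11(13)-dien-12-oic acid | C=C(C(=O)O)[C@@H]1CC[C@@]2(C)CCC[C@H](C)C2=C1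
A3 | alternative 2 | cis-4,10-dimethyl-hexahydronaphthalene 8-(tert-butyldimethylsilyl) dienol ether | CC(C)(C)[Si](C)(C)OC1=CC=C2[C@@H](C)CCC[C@]2(C)C1
A4 | alternative 2 | tert-butyl({(3Z)-4-[(6S)-2,6-dimethylcyclohex-1-en-1-yl]buta-1,3-dien-2-yl}oxy)dimethylsilane | C=C(O[Si](C)(C)C(C)(C)C)/C=C\C1=C(C)CCC[C@@H]1C
A5 | alternative 3 | spiro bis-lactone (12-oxo, 11-saturated analogue of 22, either C11 epimer) | C=C1CCC[C@@]2(C)CC[C@H](C3C(=O)O[C@@]4(CC3)C(=O)O[C@@H]3C[C@@]5(C)CCC[C@H](C)C5=C[C@@H]34)C[C@@H]12
A6 | alternative 3 | methyl 2-[(2S,4aS,8aS)-4a-methyl-8-methylidenedecahydronaphthalen-2-yl]acetate | C=C1CCC[C@@]2(C)CC[C@H](CC(=O)OC)C[C@@H]12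
A7 | alternative 3 | 13'-(iodomethyl)-11'-(trimethylsilyloxy)-11',13'-dihydroalantolactone (C11' oxygen on the face of H7') | ICC[C@]1(O[Si](C)(C)C)C(=O)O[C@@H]2C[C@@]3(C)CCC[C@H](C)C3=C[C@@H]21
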